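**Retrosynthetic overview**

1. Ring numbering: C1 = quaternary oxirane carbon carrying C7H2OBz, C2 = CHOH, C3 = CHOBz, C4=C5, C6 = oxirane CH. The oxirane is made last, by epoxidation of the C1=C6 bond of a cyclohexa-1,3-diene (C2 silyl ether, C3 benzoate); that diene comes from dehydration of a tertiary C1 carbinol.
2. Key disconnection: C3–C4 and C6–C1 are cut together. A one-pot double allylboration joins the four-carbon keto-aldehyde C7–C1(=O)–C2(OSi)–C3H=O (all four carbons and C2 from L-erythrulose) to a γ-borylallyl borane that supplies C4–C5–C6; this closes the cyclohexene (first ring) and creates C4=C5.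
3. Feature that allows this: in the six-membered ring the oxygen-bearing C3 is allylic and the oxygen-bearing C1 is homoallylic to the cis C4=C5 bond (O–C3–C4=C5–C6–C1–O, a ring-embedded (Z)-2-ene-1,5-diol), and C1 and C3 are 1,3-related through C2, so both carbonyl acceptors sit in one ketotetrose.
4. Stereochemistry: C2 from the chiral pool; C3 first set cis to the C2 oxygen by a matched reagent/Felkin pair, then inverted when the benzoate is introduced; C1 and C6 set by epoxidation anti to the C2 silyloxy group. Ring order: cyclohexene (step 6), then oxirane (step 9).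

Key step: step 6

Assumption: the borane made from (+)-α-pinene-derived (−)-Ipc2BH attacks the si face of the aldehyde, as allyl- and crotyl-diisopinocampheylboranes of this series do; L-erythrulose is taken as the commercial syrup.

**Route**

Step 1
Reactants: 1 L-erythrulose
Product: 2 3,4-O-isopropylidene-L-erythrulose
Conditions: Me2C(OMe)2, acetone, TsOH·H2O (cat.), 0 → 23 °C
Reagents that add atoms: 2,2-dimethoxypropane, COC(C)(C)OC
Why: Acid-catalysed transketalisation (acetonide formation) should tie up the vicinal 3,4-diol as the five-membered dioxolane in preference to a ketal across the carbonyl, leaving the C7 hydroxyl free and the stereocentre untouched.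

Step 2
Reactants: 2 3,4-O-isopropylidene-L-erythrulose
Product: 3 2-[(4S)-2,2-dimethyl-1,3-dioxolan-4-yl]-2-oxoethyl benzoate
Conditions: BzCl, pyridine, CH2Cl2, 0 °C
Reagents that add atoms: benzoyl chloride, O=C(Cl)c1ccccc1
Why: O-acylation of the only free, primary hydroxyl with the acid chloride installs the C7 benzoate of the target at the outset.

Step 3
Reactants: 3 2-[(4S)-2,2-dimethyl-1,3-dioxolan-4-yl]-2-oxoethyl benzoate
Product: 4 (3S)-3,4-dihydroxy-2-oxobutyl benzoate
Conditions: AcOH–H2O (4:1), 40 °C
Reagents that add atoms: none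
Why: Acid-catalysed acetal hydrolysis should free the diol without exposing the benzoate or the epimerisable α-oxy ketone to base.

Step 4
Reactants: 4 (3S)-3,4-dihydroxy-2-oxobutyl benzoate
Product: 5 (3S)-3,4-bis[(tert-butyldimethylsilyl)oxy]-2-oxobutyl benzoate
Conditions: TBSCl, imidazole, DMF, 0 → 23 °C
Reagents that add atoms: tert-butyldimethylsilyl chloride, CC(C)(C)[Si](C)(C)Cl
Why: Imidazole-promoted silyl ether formation protects both hydroxyls under nearly neutral conditions that should not enolise the ketone.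

Step 5
Reactants: 5 (3S)-3,4-bis[(tert-butyldimethylsilyl)oxy]-2-oxobutyl benzoate
Product: 6 (3S)-3-[(tert-butyldimethylsilyl)oxy]-4-hydroxy-2-oxobutyl benzoate
Conditions: HF·pyridine, pyridine, THF, 0 °C
Reagents that add atoms: none
Why: Selective desilylation should cleave the unhindered primary silyl ether much faster than the secondary one next to the ketone, exposing only the future C3 carbinol.

Step 6
Reactants: 6 (3S)-3-[(tert-butyldimethylsilyl)oxy]-4-hydroxy-2-oxobutyl benzoate; 7 allenylboronic acid pinacol ester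
Product: 11 [(1S,2S,3S)-2-[(tert-butyldimethylsilyl)oxy]-1,3-dihydroxycyclohex-4-en-1-yl]methyl benzoate, via keto-aldehyde 8 (not isolated), via allylboronate 9 (not isolated), via cyclic bis-borate 10 (not isolated)
Conditions: (COCl)2, DMSO, CH2Cl2, −78 °C; iPr2NEt, −78 °C; then borane from 7 + (−)-Ipc2BH (1.05 equiv, Et2O, −25 → 0 °C), −78 °C, 3 h; 23 → 45 °C, 24 h; NaBO3·4H2O, pH 7 buffer–THF, 23 °C
Reagents that add atoms: allenylboronic acid pinacol ester (7), C=C=CB1OC(C)(C)C(C)(C)O1
Why: Proposed new method: a Swern oxidation unveils keto-aldehyde 8 at −78 °C, the dialkylallylborane end of the reagent then adds through a chair transition state with its boron-bearing γ-carbon to the aldehyde (C3–C4 bond, giving α-boryl allylboronate 9), and on warming this boronate adds with its CH2 terminus to the tethered C1 ketone (C6–C1 bond, with shift of the double bond to C4=C5). The closest known reaction type is the one-pot double allylboration of two aldehydes with a γ-borylallyl-diisopinocampheylborane that gives 2-ene-1,5-diols, proposed here for the first time in a ring-closing mode with a ketone as the second acceptor. The cyclohexene closes in a 6-endo mode with all three allyl carbons inside the ring, through a bridged boat-like 2-oxa-3-borabicyclo[2.2.2]octene transition state that can only give the cis ring alkene. C3 is set by the isopinocampheyl groups (si-face attack) acting in the same sense as Felkin–Anh control by the C2 silyloxy centre (matched pair, 2,3-cis oxygens), the transient C4 centre by the (E)-geometry of the reagent, and C1 by delivery of the ketone oxygen to the face of the C4–B bond (this centre is erased in step 8). The step needs the aldehyde to react before the ketone, which the substrate secures because only the aldehyde is attacked by the bulky dialkylborane at −78 °C while the ketone is reached later by the tethered, less reactive boronate. Because the wanted product is the matched one, any epimerisation of the labile C2 centre of 8 should be funnelled into the same diastereomer.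

Step 7
Reactants: 11 [(1S,2S,3S)-2-[(tert-butyldimethylsilyl)oxy]-1,3-dihydroxycyclohex-4-en-1-yl]methyl benzoate
Product: 12 [(1S,2S,3R)-3-(benzoyloxy)-2-[(tert-butyldimethylsilyl)oxy]-1-hydroxycyclohex-4-en-1-yl]methyl benzoate
Conditions: BzOH, PPh3, DIAD, toluene, 0 → 23 °C
Reagents that add atoms: benzoic acid, O=C(O)c1ccccc1
Why: Mitsunobu esterification should replace the allylic C3 hydroxyl by benzoate with SN2 inversion from the open face (the C1 hydroxyl and C2 silyloxy group lie on the other face), which sets the C3 configuration of the target, while the tertiary C1 hydroxyl cannot react.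

Step 8
Reactants: 12 [(1S,2S,3R)-3-(benzoyloxy)-2-[(tert-butyldimethylsilyl)oxy]-1-hydroxycyclohex-4-en-1-yl]methyl benzoate
Product: 13 [(5R,6R)-5-(benzoyloxy)-6-[(tert-butyldimethylsilyl)oxy]cyclohexa-1,3-dien-1-yl]methyl benzoate
Conditions: Burgess reagent, benzene, 50 °C
Reagents that add atoms: none
Why: Burgess dehydration (syn elimination of the tertiary sulfamate) should remove an allylic C6 hydrogen, since the C2 hydrogen is trans to the leaving group, giving the conjugated diene and erasing the C1 stereocentre.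

Step 9
Reactants: 13 [(5R,6R)-5-(benzoyloxy)-6-[(tert-butyldimethylsilyl)oxy]cyclohexa-1,3-dien-1-yl]methyl benzoate
Product: 14 [(1S,2S,3R,6S)-3-(benzoyloxy)-2-[(tert-butyldimethylsilyl)oxy]-7-oxabicyclo[4.1.0]hept-4-en-1-yl]methyl benzoate
Conditions: mCPBA, NaHCO3, CH2Cl2, 0 °C
Reagents that add atoms: mCPBA, O=C(OO)c1cccc(Cl)c1
Why: Prilezhaev epoxidation should take the more nucleophilic trisubstituted C1=C6 bond on the face anti to the pseudoaxial C2 silyloxy group (the face of the C3 benzoate), which sets C1 and C6 of the oxirane.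

Step 10
Reactants: 14 [(1S,2S,3R,6S)-3-(benzoyloxy)-2-[(tert-butyldimethylsilyl)oxy]-7-oxabicyclo[4.1.0]hept-4-en-1-yl]methyl benzoate
Product: 15 [(1R,2S,3R,6S)-3-(benzoyloxy)-2-hydroxy-7-oxabicyclo[4.1.0]hept-4-en-1-yl]methyl benzoate
Conditions: HF·pyridine, pyridine, THF, 0 → 23 °C
Reagents that add atoms: none
Why: Fluoride-mediated silyl ether cleavage under pyridine-buffered conditions should free the C2 hydroxyl without benzoate migration or opening of the vinyl oxirane.

**Compound list**

1 | L-erythrulose, (3S)-1,3,4-trihydroxybutan-2-one | OC[C@H](O)C(=O)CO | starting material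
2 | 3,4-O-isopropylidene-L-erythrulose, 1-[(4S)-2,2-dimethyl-1,3-dioxolan-4-yl]-2-hydroxyethan-1-one | OCC(=O)[C@@H]1COC(C)(C)O1 | intermediate
3 | 2-[(4S)-2,2-dimethyl-1,3-dioxolan-4-yl]-2-oxoethyl benzoate | O=C(OCC(=O)[C@@H]1COC(C)(C)O1)c1ccccc1 | intermediate
4 | (3S)-3,4-dihydroxy-2-oxobutyl benzoate | O=C(OCC(=O)[C@@H](O)CO)c1ccccc1 | intermediate
5 | (3S)-3,4-bis[(tert-butyldimethylsilyl)oxy]-2-oxobutyl benzoate | O=C(OCC(=O)[C@@H](O[Si](C)(C)C(C)(C)C)CO[Si](C)(C)C(C)(C)C)c1ccccc1 | intermediate
6 | (3S)-3-[(tert-butyldimethylsilyl)oxy]-4-hydroxy-2-oxobutyl benzoate | O=C(OCC(=O)[C@@H](O[Si](C)(C)C(C)(C)C)CO)c1ccccc1 | intermediate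
7 | allenylboronic acid pinacol ester, 4,4,5,5-tetramethyl-2-(propa-1,2-dien-1-yl)-1,3,2-dioxaborolane | C=C=CB1OC(C)(C)C(C)(C)O1 | starting material
8 | keto-aldehyde, (3S)-3-[(tert-butyldimethylsilyl)oxy]-2,4-dioxobutyl benzoate (not isolated) | O=C(OCC(=O)[C@@H](O[Si](C)(C)C(C)(C)C)C=O)c1ccccc1 | intermediate
9 | allylboronate, (3S,4S,5S)-3-[(tert-butyldimethylsilyl)oxy]-4-[(diisopinocampheylboryl)oxy]-2-oxo-5-(4,4,5,5-tetramethyl-1,3,2-dioxaborolan-2-yl)hept-6-en-1-yl benzoate (not isolated) | O=C(OCC(=O)[C@@H](O[Si](C)(C)C(C)(C)C)[C@@H](OB([C@@H]1C[C@@H]2C[C@H]([C@H]1C)C2(C)C)[C@@H]1C[C@@H]2C[C@H]([C@H]1C)C2(C)C)[C@H](C=C)B1OC(C)(C)C(C)(C)O1)c1ccccc1 | intermediate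
10 | cyclic bis-borate, the C1 pinacol borate and C3 diisopinocampheylborinate of 11 (not isolated) | O=C(OC[C@@]1(OB2OC(C)(C)C(C)(C)O2)CC=C[C@H](OB([C@@H]2C[C@@H]3C[C@H]([C@H]2C)C3(C)C)[C@@H]2C[C@@H]3C[C@H]([C@H]2C)C3(C)C)[C@@H]1O[Si](C)(C)C(C)(C)C)c1ccccc1 | intermediate
11 | [(1S,2S,3S)-2-[(tert-butyldimethylsilyl)oxy]-1,3-dihydroxycyclohex-4-en-1-yl]methyl benzoate (all three oxygens cis) | O=C(OC[C@@]1(O)CC=C[C@H](O)[C@@H]1O[Si](C)(C)C(C)(C)C)c1ccccc1 | intermediate
12 | [(1S,2S,3R)-3-(benzoyloxy)-2-[(tert-butyldimethylsilyl)oxy]-1-hydroxycyclohex-4-en-1-yl]methyl benzoate | O=C(OC[C@@]1(O)CC=C[C@@H](OC(=O)c2ccccc2)[C@@H]1O[Si](C)(C)C(C)(C)C)c1ccccc1 | intermediate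
13 | [(5R,6R)-5-(benzoyloxy)-6-[(tert-butyldimethylsilyl)oxy]cyclohexa-1,3-dien-1-yl]methyl benzoate | O=C(OCC1=CC=C[C@@H](OC(=O)c2ccccc2)[C@@H]1O[Si](C)(C)C(C)(C)C)c1ccccc1 | intermediate
14 | [(1S,2S,3R,6S)-3-(benzoyloxy)-2-[(tert-butyldimethylsilyl)oxy]-7-oxabicyclo[4.1.0]hept-4-en-1-yl]methyl benzoate (the C2 silyl ether of 15) | O=C(OC[C@]12O[C@H]1C=C[C@@H](OC(=O)c1ccccc1)[C@@H]2O[Si](C)(C)C(C)(C)C)c1ccccc1 | intermediate
15 | [(1R,2S,3R,6S)-3-(benzoyloxy)-2-hydroxy-7-oxabicyclo[4.1.0]hept-4-en-1-yl]methyl benzoate | O=C(OC[C@]12O[C@H]1C=C[C@@H](OC(=O)c1ccccc1)[C@@H]2O)c1ccccc1 | target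

**Step count and risks**

Total step count: 10. Longest linear sequence: 10 steps (from 1; the borane of step 6 is made in the flask from 7).

Steps most likely to fail:

1. Step 6 (the proposed new method). What may go wrong: enolisation or hydration of the keto-aldehyde before it is trapped; sluggish ring-closing addition of the hindered α-boryl allylboronate to the ketone, with intermolecular addition or β-elimination of the C3 borinate taking over. Fallback with known chemistry, setting out from 6 and returning at 11: indium-mediated Barbier allylation of the ketone of 6 (allyl bromide, indium powder, THF–H2O) should give the tertiary homoallylic alcohol F1. Oxidation of its primary hydroxyl only (TEMPO, PhI(OAc)2) gives the aldehyde F2. Nozaki–Hiyama–Kishi vinylation (vinyl bromide, CrCl2, NiCl2 cat., DMF) gives the Felkin allylic alcohol F3. Ring-closing metathesis with the second-generation Grubbs catalyst (CH2Cl2, 40 °C) then forms C4=C5 and delivers 11 as its C1 epimers, both of which serve because C1 is flattened in step 8.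

2. Step 9. What may go wrong: poor facial selectivity (or attack at C4=C5) in the peracid epoxidation, and acid-induced opening of the vinyl oxirane. Fallback, setting out from 13 and returning at 14: controlled methanolysis (K2CO3, MeOH, −20 °C) removes the primary benzoate first and gives the dienyl alcohol F4. Sharpless asymmetric epoxidation (Ti(OiPr)4, L-(+)-diethyl tartrate, tBuOOH, 4 Å sieves, CH2Cl2, −20 °C) directs oxygen to C1=C6 only and, under reagent control, to the face of the C3 benzoate, giving the epoxy alcohol F5. BzCl–pyridine then returns 14.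

3. Step 7. What may go wrong: SN2′ attack of benzoate at C5 or elimination to a diene instead of clean inversion at the allylic centre. Fallback, setting out from 11 and returning at 12: Dess–Martin periodinane (NaHCO3, CH2Cl2) oxidises the allylic alcohol to the enone F6. Catalyst-controlled Corey–Bakshi–Shibata reduction (2-methyl-CBS-oxazaborolidine, BH3·SMe2, the antipode chosen to deliver hydride to the face of the C2 silyloxy group) gives the C3-epimeric allylic alcohol F7. BzCl, DMAP, pyridine acylates its secondary hydroxyl only and gives 12.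

Further compounds

F1 | step 6 | tertiary homoallylic alcohol, 3-[(tert-butyldimethylsilyl)oxy]-2,4-dihydroxy-2-(prop-2-en-1-yl)butyl benzoate (silyloxy centre as in 6, both C2 epimers) | O=C(OCC(O)(CC=C)[C@@H](O[Si](C)(C)C(C)(C)C)CO)c1ccccc1
F2 | step 6 | aldehyde, 3-[(tert-butyldimethylsilyl)oxy]-2-hydroxy-4-oxo-2-(prop-2-en-1-yl)butyl benzoate (silyloxy centre as in 6, both C2 epimers) | O=C(OCC(O)(CC=C)[C@@H](O[Si](C)(C)C(C)(C)C)C=O)c1ccccc1
F3 | step 6 | Felkin allylic alcohol, 3-[(tert-butyldimethylsilyl)oxy]-2,4-dihydroxy-2-(prop-2-en-1-yl)hex-5-en-1-yl benzoate (3,4-anti, both C2 epimers) | O=C(OCC(O)(CC=C)[C@@H](O[Si](C)(C)C(C)(C)C)[C@@H](O)C=C)c1ccccc1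
F4 | step 9 | dienyl alcohol, (1R,6R)-6-[(tert-butyldimethylsilyl)oxy]-5-(hydroxymethyl)cyclohexa-2,4-dien-1-yl benzoate | OCC1=CC=C[C@@H](OC(=O)c2ccccc2)[C@@H]1O[Si](C)(C)C(C)(C)C
F5 | step 9 | epoxy alcohol, 14 without its C7 benzoyl group | OC[C@]12O[C@H]1C=C[C@@H](OC(=O)c1ccccc1)[C@@H]2O[Si](C)(C)C(C)(C)C
F6 | step 7 | enone, [(1S,2R)-2-[(tert-butyldimethylsilyl)oxy]-1-hydroxy-3-oxocyclohex-4-en-1-yl]methyl benzoate | O=C(OC[C@@]1(O)CC=CC(=O)[C@@H]1O[Si](C)(C)C(C)(C)C)c1ccccc1
F7 | step 7 | C3-epimeric allylic alcohol, [(1S,2S,3R)-2-[(tert-butyldimethylsilyl)oxy]-1,3-dihydroxycyclohex-4-en-1-yl]methyl benzoate | O=C(OC[C@@]1(O)CC=C[C@@H](O)[C@@H]1O[Si](C)(C)C(C)(C)C)c1ccccc1
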